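**Plan**
- Retrosynthesis cuts, in this order: the benzylic C–O bond of the fumarate (ortho-quinone methide), the lactol lactone (acetal plus ester), the depsidone ester C–O bond, the two C–C bonds of ring B (carboxyl-bearing carbon to lactol-bearing carbon, and CH2-bearing carbon to the carbon of the ester oxygen), and the alkyl C–O bond of the aryl ether.
- Ring B (the lactol-fused arene) is a 2,4-dihydroxybenzoate in disguise. Going round from the ether carbon, the carbon of the ester oxygen, the CH2-bearing carbon, the phenol carbon and the carbon of the lactone carbonyl stand in 3,5-dioxo ester register, and the sixth carbon holds an aldehyde-level carbon. Ring B can therefore be condensed from an acetoacetate and an aryloxyacrylate that already carries ring A through oxygen.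
- Forward: ring A (orsellinic acid) receives its formyl carbon early, at the only free ortho position of a phenol, and carries it as a vinyl group. The chelated phenol is alkylated, ring B is annulated, and its single C–H (between two phenols) takes the benzylic carbon by a Mannich reaction.
- Then the seven-membered lactone, the aldehyde, the five-membered lactol lactone and last the fumarate ester are made.
- Stereochemistry: the E alkene comes with fumaric acid. The only stereocentre, the (R)-lactol carbon, forms racemic and is set at the end by crystallisation-induced dynamic resolution of the quinine or quinidine salt.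

Key step: step 8

Remark: the stereocentre is a hemiacetal carbon that epimerises in solution by ring–chain tautomerism, so the (R) enantiomer is defined and delivered as the crystalline solid.

**Step 1**
Reactants: 1 orsellinic acid
Product: 2 allyl 2,4-dihydroxy-6-methylbenzoate
Conditions: allyl bromide, KHCO3, DMF, rt
Reagents that add atoms: allyl bromide, C=CCBr
Why: Carboxylate alkylation (SN2): hydrogen carbonate ionises only the carboxylic acid, so the ester forms and both phenols stay free.

**Step 2**
Reactants: 2 allyl 2,4-dihydroxy-6-methylbenzoate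
Product: 3 allyl 2-hydroxy-4-(methoxymethoxy)-6-methylbenzoate
Conditions: MOMCl, i-Pr2NEt, CH2Cl2, 0 °C to rt
Reagents that add atoms: chloromethyl methyl ether, COCCl
Why: Williamson-type O-alkylation: the 2-hydroxyl is held in a hydrogen bond to the ester carbonyl, so only the 4-hydroxyl should be protected.

**Step 3**
Reactants: 3 allyl 2-hydroxy-4-(methoxymethoxy)-6-methylbenzoate
Product: 4 allyl 3-formyl-2-hydroxy-4-(methoxymethoxy)-6-methylbenzoate
Conditions: MgCl2, Et3N, paraformaldehyde, MeCN, reflux
Reagents that add atoms: paraformaldehyde (as formaldehyde), C=O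
Why: Casnati–Skattebøl magnesium-mediated ortho-formylation: the magnesium phenoxide delivers formaldehyde only to an ortho carbon, and the single free ortho carbon of 3 is C3 between the two oxygens, so the formyl carbon of ring A is placed without a regiochemical choice.

**Step 4**
Reactants: 4 allyl 3-formyl-2-hydroxy-4-(methoxymethoxy)-6-methylbenzoate
Product: 5 allyl 2-hydroxy-4-(methoxymethoxy)-6-methyl-3-vinylbenzoate
Conditions: Ph3PCH3Br, KOt-Bu (excess, covers the phenol), THF, 0 °C to rt
Reagents that add atoms: methyltriphenylphosphonium bromide, C[P+](c1ccccc1)(c1ccccc1)c1ccccc1.[Br-]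
Why: Wittig methylenation masks the aldehyde as a vinyl group that is inert to the enolate, palladium and acylation chemistry ahead, and it frees the phenol from its hydrogen bond to the formyl group.

**Step 5**
Reactants: 6 methyl 4,4-dimethoxy-3-oxobutanoate
Product: 7 methyl 2-chloro-4,4-dimethoxy-3-oxobutanoate (racemic)
Conditions: SO2Cl2, CH2Cl2, 0 °C
Reagents that add atoms: sulfuryl chloride, O=S(=O)(Cl)Cl
Why: Electrophilic α-chlorination of a β-keto ester at its doubly activated carbon; an acetal next to a carbonyl group should tolerate the hydrogen chloride formed at 0 °C.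

**Step 6**
Reactants: 5 allyl 2-hydroxy-4-(methoxymethoxy)-6-methyl-3-vinylbenzoate; 7 methyl 2-chloro-4,4-dimethoxy-3-oxobutanoate
Product: 8 methyl 2-[2-(allyloxycarbonyl)-5-(methoxymethoxy)-3-methyl-6-vinylphenoxy]-4,4-dimethoxy-3-oxobutanoate (racemic, keto–enol mixture)
Conditions: Cs2CO3, NaI (cat.), DMF, rt to 40 °C
Reagents that add atoms: none
Why: Williamson ether synthesis: the cesium phenoxide displaces chloride from the doubly activated secondary carbon (SN2), the classical way to 2-aryloxy-3-oxo esters, and so lays the diaryl ether oxygen before ring B exists.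

**Step 7**
Reactants: 8 the 2-aryloxy-3-oxo ester
Product: 9 methyl (E)-2-[2-(allyloxycarbonyl)-5-(methoxymethoxy)-3-methyl-6-vinylphenoxy]-4,4-dimethoxy-3-(trifluoromethylsulfonyloxy)but-2-enoate (triflate cis to the methyl ester)
Conditions: NaH, Et2O, 0 °C; then Tf2O, −20 to 0 °C
Reagents that add atoms: trifluoromethanesulfonic anhydride, O=S(=O)(OS(=O)(=O)C(F)(F)F)C(F)(F)F
Why: O-sulfonylation of the chelated sodium enolate (enol triflate formation) should place the triflate cis to the ester and turns the ketone carbon into the leaving-group-bearing β-carbon of an aryloxyacrylate.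

**Step 8**
Reactants: 9 the ring A aryloxyacrylate enol triflate; 10 methyl acetoacetate
Product: 12 allyl 2-[2-(dimethoxymethyl)-4,6-dihydroxy-3-(methoxycarbonyl)phenoxy]-4-(methoxymethoxy)-6-methyl-3-vinylbenzoate, via substitution adduct 11 (not isolated)
Conditions: 10 (1.3 equiv), NaH (3.5 equiv), THF, 0 °C to rt, then 65 °C; AcOH quench
Reagents that add atoms: none
Why: The sodium enolate of 10 adds through its doubly activated carbon to the triflate-bearing β-carbon of 9 and expels triflate (addition–elimination) to give 11; excess NaH keeps 11 as an extended enolate whose acetyl methyl carbon attacks the acrylate ester, as in NaH-promoted terminal acylation of β-dicarbonyl anions, and loss of methoxide with two enolisations aromatises ring B without an oxidant. The closest known reaction type is the Michael–Dieckmann [3+3] benzannulation of 3-oxoalkanoate anions with alkynoates, allenoates or acrylates that carry a β leaving group, which gives fully substituted resorcylates. Ring B closes by a 6-(enolendo)-exo-trig Claisen (Dieckmann) attack on the ester carbonyl. No stereocentre is formed, and the alkene geometry of 9 is irrelevant because the carbanion formed on addition rotates before triflate leaves and the extended enolate of 11 equilibrates its double bond. The selectivity needed is regiochemical and rests on polarity and reach: under monoanion conditions only the central carbon of 10 is nucleophilic, and once it is bonded only the methyl carbon can reach the ester through a six-membered transition state. Closure through the enolate oxygen to a 2-pyranone is reversible under the methoxide set free, whereas the aromatic bis-phenoxide is a sink.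

**Step 9**
Reactants: 12 the ring B resorcylate diaryl ether
Product: 13 allyl 2-{2-(dimethoxymethyl)-5-[(dimethylamino)methyl]-4,6-dihydroxy-3-(methoxycarbonyl)phenoxy}-4-(methoxymethoxy)-6-methyl-3-vinylbenzoate
Conditions: Me2N=CH2 I (Eschenmoser's salt), Et3N, CH2Cl2, 0 °C to rt
Reagents that add atoms: N,N-dimethylmethyleneiminium iodide, C=[N+](C)C.[I-]
Why: Phenolic Mannich reaction: the only C–H of ring B lies between its two free phenols, whereas ring A is an ether-protected, ester-bearing arene, so the benzylic carbon should enter at that position alone and leave the ring A methyl group untouched.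

**Step 10**
Reactants: 13 the Mannich base allyl ester
Product: 14 2-{2-(dimethoxymethyl)-5-[(dimethylamino)methyl]-4,6-dihydroxy-3-(methoxycarbonyl)phenoxy}-4-(methoxymethoxy)-6-methyl-3-vinylbenzoic acid
Conditions: Pd(PPh3)4 (5 mol %), morpholine, THF, rt
Reagents that add atoms: none
Why: Tsuji–Trost deallylation: zerovalent palladium ionises the allyl ester and morpholine captures the π-allyl complex, leaving the methyl ester, the acetals and the styrene untouched.

**Step 11**
Reactants: 14 the amino acid
Product: 15 methyl 6-(dimethoxymethyl)-9-[(dimethylamino)methyl]-8-hydroxy-3-(methoxymethoxy)-1-methyl-11-oxo-4-vinyl-11H-dibenzo[b,e][1,4]dioxepine-7-carboxylate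
Conditions: EDC·HCl, DMAP (cat.), CH2Cl2 (0.005 M), rt
Reagents that add atoms: none
Why: Carbodiimide (Steglich-type) lactonisation at high dilution closes the seven-membered depsidone ring (7-exo-trig) through the phenol ortho to the ether oxygen, the only hydroxyl that can reach the activated acid, as in classical depsidone lactonisations.

**Step 12**
Reactants: 15 the vinyl depsidone
Product: 17 methyl 6-(dimethoxymethyl)-9-[(dimethylamino)methyl]-4-formyl-8-hydroxy-3-(methoxymethoxy)-1-methyl-11-oxo-11H-dibenzo[b,e][1,4]dioxepine-7-carboxylate, via vicinal diol 16 (not isolated)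
Conditions: OsO4 (2 mol %), NaIO4, 2,6-lutidine, 1,4-dioxane/H2O, rt
Reagents that add atoms: osmium tetroxide, O=[Os](=O)(=O)=O (catalytic oxygen carrier); sodium periodate, [Na+].[O-]I(=O)(=O)=O (stoichiometric oxygen source)
Why: Lemieux–Johnson oxidation: OsO4 dihydroxylates the only alkene left (the allyl group is gone) and periodate cleaves the diol to the aryl aldehyde, while the amine is largely protonated in the buffered medium and the electron-poor phenol ring should not be attacked.

**Step 13**
Reactants: 17 the formyl depsidone
Product: 19 trimethylammonium tosylate of the lactol lactone (depsidone with 4-formyl, 3,8-dihydroxy, 1-methyl, 9-CH2NMe3+ and a 3-hydroxyphthalide fused across C6–C7; racemic lactol), via acetal-bearing ammonium tosylate 18 (not isolated)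
Conditions: MeOTs, MeCN, 50 °C; evaporate; then 2 M aq HCl/THF, 50 °C; evaporate, triturate
Reagents that add atoms: methyl p-toluenesulfonate, COS(=O)(=O)c1ccc(C)cc1; water, O
Why: Menshutkin quaternisation makes the amine a leaving group at a stage where no acidic hydroxyl competes for the methylating agent; aqueous acid then cleaves the MOM ether and the acetal, and the aldehyde hydrate closes onto the neighbouring methyl ester (5-exo-trig, neighbouring-group ester cleavage) to give the hydroxyphthalide as the racemic lactol, the ammonium group being inert in acid.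

**Step 14**
Reactants: 19 the lactol lactone ammonium tosylate; 20 fumaric acid
Product: 22 racemic target (lactol carbon unresolved), via ortho-quinone methide 21 (not isolated)
Conditions: 20 (10 equiv), i-Pr2NEt (12 equiv), DMF, 60 °C; cold 1 M HCl work-up
Reagents that add atoms: none
Why: Base-induced 1,4-elimination of trimethylamine from the ortho-hydroxybenzylammonium salt gives the ortho-quinone methide 21, and hydrogen fumarate in large excess adds to its methylene carbon (oxa-Michael addition with rearomatisation) to give the benzylic half ester; ring A, deactivated by its formyl group, should not compete as a carbon nucleophile.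

**Step 15**
Reactants: 22 racemic target
Product: 23 quininium or quinidinium salt of the (R)-lactol acid
Conditions: quinine or quinidine (1.0 equiv, the appropriate one for the (R) lactol), acetone, 40 °C to 20 °C, seeded stirred slurry
Reagents that add atoms: quinine or quinidine, C=CC1CN2CCC1CC2C(C3=C4C=C(C=CC4=NC=C3)OC)O
Why: Crystallisation-induced diastereomer transformation (dynamic resolution): the lactol carbon epimerises in solution through the ring-opened formyl carboxylate while one diastereomeric salt crystallises, so the (R) configuration is set by the resolving base; the pseudo-enantiomer with which the salt of the (R) lactol proves the less soluble one is meant.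

**Step 16**
Reactants: 23 quininium or quinidinium salt
Product: 24 target, (R)-lactol, E-fumarate half ester
Conditions: 0.5 M aq HCl, 0 °C, slurry; filter, wash with cold water, dry in vacuo
Reagents that add atoms: none
Why: Salt break by acid–base exchange in a slurry: the alkaloid dissolves as its hydrochloride while the free acid stays solid, so the labile lactol centre is given no time in solution to epimerise.

**Compound list**
1 | orsellinic acid (2,4-dihydroxy-6-methylbenzoic acid) | Cc1cc(O)cc(O)c1C(=O)O | starting material
2 | allyl 2,4-dihydroxy-6-methylbenzoate | Cc1cc(O)cc(O)c1C(=O)OCC=C | intermediate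
3 | allyl 2-hydroxy-4-(methoxymethoxy)-6-methylbenzoate | Cc1cc(OCOC)cc(O)c1C(=O)OCC=C | intermediate
4 | allyl 3-formyl-2-hydroxy-4-(methoxymethoxy)-6-methylbenzoate | Cc1cc(OCOC)c(C=O)c(O)c1C(=O)OCC=C | intermediate
5 | allyl 2-hydroxy-4-(methoxymethoxy)-6-methyl-3-vinylbenzoate | Cc1cc(OCOC)c(C=C)c(O)c1C(=O)OCC=C | intermediate
6 | methyl 4,4-dimethoxy-3-oxobutanoate | COC(OC)C(=O)CC(=O)OC | starting material
7 | methyl 2-chloro-4,4-dimethoxy-3-oxobutanoate (racemic) | COC(OC)C(=O)C(Cl)C(=O)OC | intermediate
8 | methyl 2-[2-(allyloxycarbonyl)-5-(methoxymethoxy)-3-methyl-6-vinylphenoxy]-4,4-dimethoxy-3-oxobutanoate (racemic) | Cc1cc(OCOC)c(C=C)c(OC(C(=O)OC)C(=O)C(OC)OC)c1C(=O)OCC=C | intermediate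
9 | methyl (E)-2-[2-(allyloxycarbonyl)-5-(methoxymethoxy)-3-methyl-6-vinylphenoxy]-4,4-dimethoxy-3-(trifluoromethylsulfonyloxy)but-2-enoate | Cc1cc(OCOC)c(C=C)c(O/C(C(=O)OC)=C(/OS(=O)(=O)C(F)(F)F)C(OC)OC)c1C(=O)OCC=C | intermediate
10 | methyl acetoacetate | CC(=O)CC(=O)OC | starting material
11 | dimethyl 4-acetyl-2-[2-(allyloxycarbonyl)-5-(methoxymethoxy)-3-methyl-6-vinylphenoxy]-3-(dimethoxymethyl)pent-2-enedioate (substitution adduct, not isolated) | Cc1cc(OCOC)c(C=C)c(OC(C(=O)OC)=C(C(OC)OC)C(C(C)=O)C(=O)OC)c1C(=O)OCC=C | intermediate
12 | allyl 2-[2-(dimethoxymethyl)-4,6-dihydroxy-3-(methoxycarbonyl)phenoxy]-4-(methoxymethoxy)-6-methyl-3-vinylbenzoate | Cc1cc(OCOC)c(C=C)c(Oc2c(O)cc(O)c(C(=O)OC)c2C(OC)OC)c1C(=O)OCC=C | intermediate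
13 | allyl 2-{2-(dimethoxymethyl)-5-[(dimethylamino)methyl]-4,6-dihydroxy-3-(methoxycarbonyl)phenoxy}-4-(methoxymethoxy)-6-methyl-3-vinylbenzoate | Cc1cc(OCOC)c(C=C)c(Oc2c(O)c(CN(C)C)c(O)c(C(=O)OC)c2C(OC)OC)c1C(=O)OCC=C | intermediate
14 | 2-{2-(dimethoxymethyl)-5-[(dimethylamino)methyl]-4,6-dihydroxy-3-(methoxycarbonyl)phenoxy}-4-(methoxymethoxy)-6-methyl-3-vinylbenzoic acid | Cc1cc(OCOC)c(C=C)c(Oc2c(O)c(CN(C)C)c(O)c(C(=O)OC)c2C(OC)OC)c1C(=O)O | intermediate
15 | methyl 6-(dimethoxymethyl)-9-[(dimethylamino)methyl]-8-hydroxy-3-(methoxymethoxy)-1-methyl-11-oxo-4-vinyl-11H-dibenzo[b,e][1,4]dioxepine-7-carboxylate | Cc1cc(OCOC)c(C=C)c2c1C(=O)Oc1c(CN(C)C)c(O)c(C(=O)OC)c(C(OC)OC)c1O2 | intermediate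
16 | 4-(1,2-dihydroxyethyl) analogue of 15 (racemic vicinal diol, not isolated) | Cc1cc(OCOC)c(C(O)CO)c2c1C(=O)Oc1c(CN(C)C)c(O)c(C(=O)OC)c(C(OC)OC)c1O2 | intermediate
17 | methyl 6-(dimethoxymethyl)-9-[(dimethylamino)methyl]-4-formyl-8-hydroxy-3-(methoxymethoxy)-1-methyl-11-oxo-11H-dibenzo[b,e][1,4]dioxepine-7-carboxylate | Cc1cc(OCOC)c(C=O)c2c1C(=O)Oc1c(CN(C)C)c(O)c(C(=O)OC)c(C(OC)OC)c1O2 | intermediate
18 | 9-(trimethylammoniomethyl) analogue of 17, p-toluenesulfonate (not isolated) | Cc1cc(OCOC)c(C=O)c2c1C(=O)Oc1c(C[N+](C)(C)C)c(O)c(C(=O)OC)c(C(OC)OC)c1O2.Cc1ccc(cc1)S(=O)(=O)[O-] | intermediate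
19 | lactol lactone ammonium tosylate: 4-formyl-3,8-dihydroxy-1-methyl depsidone with 9-CH2NMe3+ and 3-hydroxyphthalide fused at C6–C7 (lactol carbon on C6, lactone carbonyl on C7; racemic) | Cc1cc(O)c(C=O)c2c1C(=O)Oc1c(C[N+](C)(C)C)c(O)c3c(c1O2)C(O)OC3=O.Cc1ccc(cc1)S(=O)(=O)[O-] | intermediate
20 | fumaric acid | OC(=O)/C=C/C(=O)O | starting material
21 | ortho-quinone methide of ring B (9-methylene-8-oxo dienone, not isolated) | Cc1cc(O)c(C=O)c2c1C(=O)OC1=C(O2)C3=C(C(=O)OC3O)C(=O)C1=C | intermediate
22 | racemic target: (E)-fumaric acid half ester of the 9-hydroxymethyl lactol lactone depsidone, lactol carbon unresolved | Cc1cc(O)c(C=O)c2c1C(=O)Oc1c(COC(=O)/C=C/C(=O)O)c(O)c3c(c1O2)C(O)OC3=O | intermediate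
23 | quininium or quinidinium salt of the (R)-lactol fumarate half ester (alkaloid stereocentres left unspecified in the SMILES here and in step 15) | Cc1cc(O)c(C=O)c2c1C(=O)Oc1c(COC(=O)/C=C/C(=O)[O-])c(O)c3c(c1O2)[C@H](O)OC3=O.C=CC1C[NH+]2CCC1CC2C(C3=C4C=C(C=CC4=NC=C3)OC)O | intermediate
24 | CNP0379578.1, (R)-lactol, E-fumarate half ester | Cc1cc(O)c(C=O)c2c1C(=O)Oc1c(COC(=O)/C=C/C(=O)O)c(O)c3c(c1O2)[C@H](O)OC3=O | target

**Count and risks**
Total: 16 steps. Longest linear sequence: 15 steps (steps 1–4 and 6–16, from orsellinic acid); step 5 is a one-step branch.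

Step 8 (benzannulation). The enolate may attack the sulfur of the triflate and merely return the enolate of 8, the adduct may close through oxygen to a 2-pyranone and stall, or the terminal enolate may not form. The fallback sets out from 9 and makes the first C–C bond by cross-coupling instead of conjugate addition. Negishi coupling with the Reformatsky reagent BrZnCH2CO2Me (Pd(PPh3)4, THF, 50 °C) should give the glutaconate diester F1. C-Acetylation of its lithium dienolate (LiN(SiMe3)2, 1-acetylimidazole, THF, −78 °C) leads to 11, which is isolated and cyclised with NaH in THF at 65 °C, returning to the route at 12.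

Step 14 (fumarate by way of the quinone methide). The quinone methide may be captured by a phenoxide or lactol oxygen of a second molecule (oligomerisation), or the carboxylate addition may revert. The fallback sets out from 19 and separates C–O bond formation from acylation. In aqueous NaHCO3/MeCN at 50 °C, water in solvent quantity traps the quinone methide to give the benzylic alcohol, racemic salazinic acid F2. Ring opening of maleic anhydride by this primary alcohol (THF, Et3N cat., 0 °C) gives the maleate half ester F3. Iodine-catalysed Z-to-E isomerisation under visible light returns to the route at 22.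

Step 15 (dynamic resolution). No salt may crystallise, the salt of the wrong lactol epimer may crystallise with either base, or epimerisation in solution may be too slow to drain the mother liquor. The fallback sets out from 22 and replaces crystallisation by chromatography. Preparative supercritical-fluid chromatography on a chiral amylose carbamate phase (CO2/MeOH with formic acid, 5 °C) separates the lactol enantiomers. The (S) fraction is re-equilibrated in warm acetone and recycled. The (R) fraction is evaporated cold and crystallised, returning to the route at 24; no new compound is made (F0).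

**Further compounds**
F1 | step 8 | dimethyl (Z)-2-[2-(allyloxycarbonyl)-5-(methoxymethoxy)-3-methyl-6-vinylphenoxy]-3-(dimethoxymethyl)pent-2-enedioate | Cc1cc(OCOC)c(C=C)c(O/C(C(=O)OC)=C(/CC(=O)OC)C(OC)OC)c1C(=O)OCC=C
F2 | step 14 | racemic salazinic acid (9-hydroxymethyl lactol lactone depsidone) | Cc1cc(O)c(C=O)c2c1C(=O)Oc1c(CO)c(O)c3c(c1O2)C(O)OC3=O
F3 | step 14 | (Z)-maleic acid half ester of F2 | Cc1cc(O)c(C=O)c2c1C(=O)Oc1c(COC(=O)/C=C\C(=O)O)c(O)c3c(c1O2)C(O)OC3=O
F0 | step 15 | none | none
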